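**Retrosynthetic overview**
1. The C5=CH bond of the triene is cut (Knoevenagel retron). This gives a 6,8-dione half and a 6'-hydroxy half that carries a C3' propenal. Both halves come from one diol, so a single core synthesis serves twice.
2. Both orsellinates trace back to one esterification of the C7 tertiary alcohol of the common bicyclic ketol with a silylated aroyl triflate.
3. The carbocycle C4a-C5-C6-C7-C8-C8a is contracted by an alpha-ketol retron to a cyclopentene in which C7 is the carbonyl carbon of an acetyl group on C8. The pyran is opened to C1H2OH plus a C4≡C3 enyne. Ring enlargement and pyran closure run in one flask.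
4. Enabling feature: the C8 ketone stands next to the tertiary carbinol C7 bearing CH3 (a 2-hydroxy-2-methyl ketone inside the ring). It is conjugated through C8a=C4a with the pyran enol ether C4=C3-O2, so the six-membered isomer is the thermodynamic sink, and C6 carries the oxygen that makes it the migrating carbon.
5. Ring order: cyclopentene (bought, source of C6), then the six-membered carbocycle, then the pyran. The arenes are bought as orsellinic acid.

Key step: step 8

Assumption: (E)-pent-2-en-4-yn-1-ol, (R)-4-(tert-butyldimethylsilyloxy)cyclopent-2-en-1-one and orsellinic acid are taken as commercial.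
Conventions: locants are those of 1H-isochromene (C1, O2, C3, C4, C4a, C5 to C8, C8a) and are also used for the same atoms in the monocyclic precursors. Primes mark the 6'-hydroxy half of the dimer. TBS = tert-butyldimethylsilyl, TES = triethylsilyl.

**Route**

Step 1
Reactants: 1 (E)-pent-2-en-4-yn-1-ol
Product: 2 (E)-5-(tert-butyldimethylsilyloxy)pent-3-en-1-yne
Conditions: TBSCl, imidazole, CH2Cl2, 0 °C to rt
Reagents that add atoms: tert-butyldimethylsilyl chloride, CC(C)(C)[Si](C)(C)Cl
Why: Imidazole-promoted O-silylation of a primary alcohol masks the hydroxyl against the later organolithium steps and leaves the terminal alkyne C–H free.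

Step 2
Reactants: 3 (R)-4-(tert-butyldimethylsilyloxy)cyclopent-2-en-1-one
Product: 4 (R)-4-(tert-butyldimethylsilyloxy)-2-(hydroxymethyl)cyclopent-2-en-1-one
Conditions: 37% aq. HCHO, Bu3P (20 mol %), CHCl3–MeOH, rt
Reagents that add atoms: formaldehyde, C=O
Why: Morita–Baylis–Hillman hydroxymethylation, in which the weakly basic phosphine adds reversibly to the beta carbon, the enolate captures formaldehyde at the alpha carbon, and the silyloxy-bearing stereocentre stays untouched because no alpha-prime enolate (the entry to E1cB loss of the silyloxy group) is formed.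

Step 3
Reactants: 4 (R)-4-(tert-butyldimethylsilyloxy)-2-(hydroxymethyl)cyclopent-2-en-1-one
Product: 5 (R)-4-(tert-butyldimethylsilyloxy)-2-(triethylsilyloxymethyl)cyclopent-2-en-1-one
Conditions: TESCl, imidazole, CH2Cl2, 0 °C
Reagents that add atoms: chlorotriethylsilane, CC[Si](Cl)(CC)CC
Why: Standard silylation; the primary TES ether should survive organolithium reagents and pyridinium chlorochromate yet is far more acid-labile than the TBS ethers, which is what step 7 needs.

Step 4
Reactants: 2 (E)-5-(tert-butyldimethylsilyloxy)pent-3-en-1-yne; 5 (R)-4-(tert-butyldimethylsilyloxy)-2-(triethylsilyloxymethyl)cyclopent-2-en-1-one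
Product: 7 (4R)-4-(tert-butyldimethylsilyloxy)-1-[(E)-5-(tert-butyldimethylsilyloxy)pent-3-en-1-ynyl]-2-(triethylsilyloxymethyl)cyclopent-2-en-1-ol (both carbinol epimers), via lithium acetylide 6 (not isolated)
Conditions: 2, n-BuLi, THF, −78 °C; then 5, −78 °C; aq. NH4Cl
Reagents that add atoms: none
Why: 1,2-Addition of a lithium acetylide to the enone carbonyl (hard nucleophile and low temperature exclude conjugate addition and elimination); the new carbinol centre is of no consequence because step 5 makes it trigonal.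

Step 5
Reactants: 7 tertiary bis-allylic/propargylic alcohol
Product: 8 (R)-5-(tert-butyldimethylsilyloxy)-3-[(E)-5-(tert-butyldimethylsilyloxy)pent-3-en-1-ynyl]-2-(triethylsilyloxymethyl)cyclopent-2-en-1-one
Conditions: pyridinium chlorochromate, 4 Å MS, CH2Cl2, rt
Reagents that add atoms: pyridinium chlorochromate (delivers the carbonyl oxygen), [O-][Cr](=O)(=O)Cl.c1cc[nH+]cc1
Why: Babler–Dauben oxidative transposition, in which the tertiary allylic chromate ester undergoes a [3,3]-shift to C8 and is oxidised there, placing the ketone next to the silyloxy-bearing C6 and the enyne on the beta carbon C4a without touching the C6 stereocentre.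

Step 6
Reactants: 8 enynone
Product: 9 (1S,5R)-5-(tert-butyldimethylsilyloxy)-1-(1-ethoxyvinyl)-3-[(E)-5-(tert-butyldimethylsilyloxy)pent-3-en-1-ynyl]-2-(triethylsilyloxymethyl)cyclopent-2-en-1-ol (hydroxyl cis to the ring OTBS group)
Conditions: ethyl vinyl ether, t-BuLi, THF, −78 to 0 °C; then 8, −78 °C; aq. NH4Cl
Reagents that add atoms: ethyl vinyl ether, C=COCC (lithiated in the flask)
Why: 1,2-Addition of the acyl anion equivalent 1-ethoxyvinyllithium (the classical entry from cyclopentanones to 1-acetylcyclopentanols); the nucleophile should approach the face anti to the adjacent C6 silyloxy group, which sets C8 as S with its hydroxyl cis to OTBS.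

Step 7
Reactants: 9 ethoxyvinyl carbinol
Product: 10 1-[(1S,5R)-5-(tert-butyldimethylsilyloxy)-1-hydroxy-2-(hydroxymethyl)-3-[(E)-5-(tert-butyldimethylsilyloxy)pent-3-en-1-ynyl]cyclopent-2-en-1-yl]ethan-1-one
Conditions: AcOH–THF–H2O (3:1:1), 0 °C to rt
Reagents that add atoms: water (carbonyl oxygen of the acetyl group), O
Why: Acid hydrolysis of the enol ether to the methyl ketone with simultaneous solvolysis of the primary TES ether, both much faster than cleavage of TBS ethers, and without risk to C8 because an alpha-acyl carbinol resists ionisation.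

Step 8
Reactants: 10 acetyl cyclopentenol
Product: 12 (6R,7R)-6-(tert-butyldimethylsilyloxy)-7-hydroxy-7-methyl-3-[(E)-3-(tert-butyldimethylsilyloxy)prop-1-enyl]-1,5,6,7-tetrahydro-8H-isochromen-8-one, via ring-enlarged enynone ketol 11 (not isolated)
Conditions: Sc(OTf)3 (10 mol %), 4 Å MS, CH2Cl2, 0 °C to rt; then Ph3PAuNTf2 (3 mol %), same flask, rt
Reagents that add atoms: none
Why: Sc(OTf)3 should bind the C8 hydroxyl and the acetyl oxygen of 10 in a five-membered chelate, the ring bond C8–C6 then shifts to the acetyl carbon (C7) while C8 becomes the ketone, and the cyclopentene is enlarged to the cyclohexenone of 11; this is the alpha-ketol (acyloin) rearrangement in its 5-to-6 form, known from 1-acylcyclopentanols and from the D-homoannulation of 17-hydroxy-20-oxo steroids. Ph3PAuNTf2 added to the same flask activates the alkyne, the C1 hydroxyl adds to C3 and protodeauration at C4 follows, so the carbocycle arises by 1,2-shift (insertion of C7 into C8–C6) and the pyran by 6-endo-dig hydroalkoxylation, the closure known from 2-alkynylbenzyl alcohols to 1H-isochromenes. The only new stereocentre, C7, is set by 1,2-chirality transfer from C8, which is destroyed: in the syn-periplanar chelate C6 faces one side of the acetyl carbonyl only and migrates with retention, so the new carbinol oxygen should end cis to the C6 silyloxy group (6R,7R). The step needs migration of C6 and not of the equally aligned alkenyl carbon C8a; the oxygen substituent on C6 raises its migratory aptitude, only this shift leaves the new ketone conjugated with C8a=C4a, and the shift is reversible so that a misdirected product can return. It also needs 6-endo and not 5-exo closure, which the polarisation of the alkyne secures, because C3 is distal to the enone and carries the propenyl donor. Both events are isomerisations without by-product, and the vinylogous ester O2–C3=C4–C4a=C8a–C8=O formed last is the sink that drains the equilibria.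

Step 9
Reactants: 13 orsellinic acid (2,4-dihydroxy-6-methylbenzoic acid)
Product: 14 tert-butyldimethylsilyl 2,4-bis(tert-butyldimethylsilyloxy)-6-methylbenzoate
Conditions: TBSCl (3.5 equiv), imidazole, DMF, rt
Reagents that add atoms: tert-butyldimethylsilyl chloride, CC(C)(C)[Si](C)(C)Cl
Why: Exhaustive imidazole-promoted silylation of both phenols and the carboxyl group at room temperature, which avoids the thermal decarboxylation of orsellinic acid.

Step 10
Reactants: 14 tris-silylated orsellinic acid
Product: 15 2,4-bis(tert-butyldimethylsilyloxy)-6-methylbenzoyl chloride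
Conditions: (COCl)2, DMF (cat.), CH2Cl2, 0 °C to rt
Reagents that add atoms: oxalyl chloride (chlorine), O=C(Cl)C(=O)Cl
Why: Conversion of a silyl ester into the acid chloride by the Vilsmeier reagent from oxalyl chloride and DMF, a neutral process that releases no HCl and so leaves the aryl silyl ethers intact.

Step 11
Reactants: 12 bicyclic ketol; 15 aroyl chloride
Product: 17 (6R,7R)-6-(tert-butyldimethylsilyloxy)-7-methyl-8-oxo-3-[(E)-3-(tert-butyldimethylsilyloxy)prop-1-enyl]-5,6,7,8-tetrahydro-1H-isochromen-7-yl 2,4-bis(tert-butyldimethylsilyloxy)-6-methylbenzoate, via aroyl triflate 16 (not isolated)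
Conditions: 15, AgOTf, CH2Cl2, −78 °C; then 12, 2,6-di-tert-butyl-4-methylpyridine, −78 to 0 °C
Reagents that add atoms: none
Why: Acylation through an aroyl triflate (the known benzoyl triflate esterification of hindered alcohols): the electron-rich 2,6-disubstituted aroyl group ionises towards a linear acylium ion small enough for the tertiary C7 hydroxyl, the non-basic medium prevents silyl migration from O6 to O7, and the C7–O bond is not broken, so the configuration is kept.

Step 12
Reactants: 17 fully silylated ester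
Product: 18 (6R,7R)-6-hydroxy-3-[(E)-3-hydroxyprop-1-enyl]-7-methyl-8-oxo-5,6,7,8-tetrahydro-1H-isochromen-7-yl 2,4-bis(tert-butyldimethylsilyloxy)-6-methylbenzoate
Conditions: 48% aq. HF, MeCN, 0 °C
Reagents that add atoms: none
Why: Chemoselective desilylation, since under acidic fluoride alkyl silyl ethers are cleaved through O-protonation much faster than the less basic aryl silyl ethers, so both alkyl TBS groups should fall while the two aryl TBS groups stay.

Step 13
Reactants: 18 diol
Product: 19 (6R,7R)-3-[(E)-3-acetoxyprop-1-enyl]-6-hydroxy-7-methyl-8-oxo-5,6,7,8-tetrahydro-1H-isochromen-7-yl 2,4-bis(tert-butyldimethylsilyloxy)-6-methylbenzoate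
Conditions: Ac2O (1.05 equiv), pyridine, CH2Cl2, −20 °C
Reagents that add atoms: acetic anhydride, CC(=O)OC(C)=O
Why: Kinetically selective acetylation of the unhindered primary allylic alcohol over the secondary C6 hydroxyl, which is flanked by the quaternary C7.

Step 14
Reactants: 19 hydroxy acetate
Product: 20 (R)-3-[(E)-3-acetoxyprop-1-enyl]-7-methyl-6,8-dioxo-5,6,7,8-tetrahydro-1H-isochromen-7-yl 2,4-bis(tert-butyldimethylsilyloxy)-6-methylbenzoate
Conditions: Dess–Martin periodinane, CH2Cl2, 0 °C, argon
Reagents that add atoms: none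
Why: Dess–Martin oxidation of the secondary alcohol under near-neutral conditions; C6 has done its work as stereochemical relay and is erased, while the quaternary C7 cannot epimerise.

Step 15
Reactants: 18 diol
Product: 21 (6R,7R)-6-hydroxy-7-methyl-8-oxo-3-[(E)-3-oxoprop-1-enyl]-5,6,7,8-tetrahydro-1H-isochromen-7-yl 2,4-bis(tert-butyldimethylsilyloxy)-6-methylbenzoate
Conditions: MnO2 (activated), CH2Cl2, rt
Reagents that add atoms: none
Why: Manganese dioxide oxidation is selective for the allylic primary alcohol and should leave the non-allylic C6 hydroxyl and the E-alkene unchanged.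

Step 16
Reactants: 20 dione half; 21 enal half
Product: 22 tetrakis-TBS ether of the target (C5=CH bond with the chain syn to C6=O, E-alkene between the halves)
Conditions: ethylenediammonium diacetate (20 mol %), 4 Å MS, CH2Cl2, rt, argon, dark
Reagents that add atoms: none
Why: Knoevenagel condensation through the iminium ion of 21, in which C5 of 20 (alpha to the C6 ketone and vinylogously alpha to the C8 ketone) is the only nucleophilic site that can lose water after addition, and the reversible amine catalysis should settle the new C5=CH bond with the chain away from C4–H while the E-alkene of 21 is kept.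

Step 17
Reactants: 22 tetrakis-TBS ether
Product: 23 target CNP0239166.2
Conditions: Bu4NF–AcOH (1:1), THF, 0 °C
Reagents that add atoms: none
Why: Fluoride desilylation of aryl silyl ethers is fast because a stabilised phenoxide leaves, and the acetic acid buffer should protect the allylic acetate and suppress aroyl migration from O7' to O6'.

**Compound list**
1 | (E)-pent-2-en-4-yn-1-ol | C#C/C=C/CO | starting material
2 | (E)-5-(tert-butyldimethylsilyloxy)pent-3-en-1-yne | C#C/C=C/CO[Si](C)(C)C(C)(C)C | intermediate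
3 | (R)-4-(tert-butyldimethylsilyloxy)cyclopent-2-en-1-one | O=C1C=C[C@H](O[Si](C)(C)C(C)(C)C)C1 | starting material
4 | (R)-4-(TBSO)-2-(hydroxymethyl)cyclopent-2-en-1-one | O=C1C(CO)=C[C@H](O[Si](C)(C)C(C)(C)C)C1 | intermediate
5 | (R)-4-(TBSO)-2-(TESOCH2)cyclopent-2-en-1-one | O=C1C(CO[Si](CC)(CC)CC)=C[C@H](O[Si](C)(C)C(C)(C)C)C1 | intermediate
6 | lithium acetylide of 2 | [Li]C#C/C=C/CO[Si](C)(C)C(C)(C)C | intermediate (not isolated)
7 | (4R)-tertiary alcohol, carbinol epimers | OC1(C#C/C=C/CO[Si](C)(C)C(C)(C)C)C(CO[Si](CC)(CC)CC)=C[C@H](O[Si](C)(C)C(C)(C)C)C1 | intermediate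
8 | (R)-5-(TBSO)-3-enynyl-2-(TESOCH2)cyclopent-2-en-1-one | O=C1C(CO[Si](CC)(CC)CC)=C(C#C/C=C/CO[Si](C)(C)C(C)(C)C)C[C@H]1O[Si](C)(C)C(C)(C)C | intermediate
9 | (1S,5R)-1-(1-ethoxyvinyl) carbinol | C=C(OCC)[C@]1(O)C(CO[Si](CC)(CC)CC)=C(C#C/C=C/CO[Si](C)(C)C(C)(C)C)C[C@H]1O[Si](C)(C)C(C)(C)C | intermediate
10 | (1S,5R)-1-acetyl-2-(hydroxymethyl)cyclopent-2-en-1-ol | CC(=O)[C@]1(O)C(CO)=C(C#C/C=C/CO[Si](C)(C)C(C)(C)C)C[C@H]1O[Si](C)(C)C(C)(C)C | intermediate
11 | (5R,6R)-5-(TBSO)-6-hydroxy-2-(hydroxymethyl)-6-methyl-3-enynylcyclohex-2-en-1-one | OCC1=C(C#C/C=C/CO[Si](C)(C)C(C)(C)C)C[C@@H](O[Si](C)(C)C(C)(C)C)[C@@](C)(O)C1=O | intermediate (not isolated)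
12 | (6R,7R)-bicyclic ketol | CC(C)(C)[Si](C)(C)OC/C=C/C1=CC2=C(CO1)C(=O)[C@](C)(O)[C@H](O[Si](C)(C)C(C)(C)C)C2 | intermediate
13 | orsellinic acid | Cc1cc(O)cc(O)c1C(=O)O | starting material
14 | TBS 2,4-bis(TBSO)-6-methylbenzoate | Cc1cc(O[Si](C)(C)C(C)(C)C)cc(O[Si](C)(C)C(C)(C)C)c1C(=O)O[Si](C)(C)C(C)(C)C | intermediate
15 | 2,4-bis(TBSO)-6-methylbenzoyl chloride | Cc1cc(O[Si](C)(C)C(C)(C)C)cc(O[Si](C)(C)C(C)(C)C)c1C(=O)Cl | intermediate
16 | 2,4-bis(TBSO)-6-methylbenzoyl triflate | Cc1cc(O[Si](C)(C)C(C)(C)C)cc(O[Si](C)(C)C(C)(C)C)c1C(=O)OS(=O)(=O)C(F)(F)F | intermediate (not isolated)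
17 | (6R,7R)-fully silylated C7 ester | CC(C)(C)[Si](C)(C)OC/C=C/C1=CC2=C(CO1)C(=O)[C@](C)(OC(=O)c1c(C)cc(O[Si](C)(C)C(C)(C)C)cc1O[Si](C)(C)C(C)(C)C)[C@H](O[Si](C)(C)C(C)(C)C)C2 | intermediate
18 | (6R,7R)-diol, branching point | OC/C=C/C1=CC2=C(CO1)C(=O)[C@](C)(OC(=O)c1c(C)cc(O[Si](C)(C)C(C)(C)C)cc1O[Si](C)(C)C(C)(C)C)[C@H](O)C2 | intermediate
19 | (6R,7R)-hydroxy acetate | CC(=O)OC/C=C/C1=CC2=C(CO1)C(=O)[C@](C)(OC(=O)c1c(C)cc(O[Si](C)(C)C(C)(C)C)cc1O[Si](C)(C)C(C)(C)C)[C@H](O)C2 | intermediate
20 | (R)-6,8-dione half | CC(=O)OC/C=C/C1=CC2=C(CO1)C(=O)[C@](C)(OC(=O)c1c(C)cc(O[Si](C)(C)C(C)(C)C)cc1O[Si](C)(C)C(C)(C)C)C(=O)C2 | intermediate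
21 | (6R,7R)-enal half | O=C/C=C/C1=CC2=C(CO1)C(=O)[C@](C)(OC(=O)c1c(C)cc(O[Si](C)(C)C(C)(C)C)cc1O[Si](C)(C)C(C)(C)C)[C@H](O)C2 | intermediate
22 | tetrakis-TBS ether of the target | CC(=O)OC/C=C/C1=CC2=C(CO1)C(=O)[C@](C)(OC(=O)c1c(C)cc(O[Si](C)(C)C(C)(C)C)cc1O[Si](C)(C)C(C)(C)C)C(=O)/C2=C\C=C\C1=CC2=C(CO1)C(=O)[C@](C)(OC(=O)c1c(C)cc(O[Si](C)(C)C(C)(C)C)cc1O[Si](C)(C)C(C)(C)C)[C@H](O)C2 | intermediate
23 | CNP0239166.2, (7R,6'R,7'R) | CC(=O)OC/C=C/C1=CC2=C(CO1)C(=O)[C@](C)(OC(=O)c1c(C)cc(O)cc1O)C(=O)/C2=C\C=C\C1=CC2=C(CO1)C(=O)[C@](C)(OC(=O)c1c(C)cc(O)cc1O)[C@H](O)C2 | target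

**Step count**
Total step count: 17.
Longest linear sequence: 13 steps (2, 3, 4, 5, 6, 7, 8, 11, 12, 13, 14, 16, 17).

**Steps most likely to fail**

Step 8.
- Risk: migration of the alkenyl carbon C8a in place of C6, leakage through a non-chelated conformer with loss of facial control at C7, or 5-exo closure of the alcohol onto the alkyne.
- Fallback, from 9 back to 12: the two isomerisations are uncoupled. The ring enlargement is moved to a substrate with a single free hydroxyl and a stoichiometric chelating metal.
- Oxalic acid on wet silica gel in CH2Cl2 should hydrolyse only the enol ether of 9 to the TES-protected acetyl carbinol F1.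
- Heating F1 with Al(OtBu)3 in toluene turns it into its aluminium alkoxide chelate. Under equilibrating conditions that return any product of alkenyl migration to the pool, this should give the TES-protected ring-enlarged ketol F2.
- AcOH–THF–H2O then frees the C1 hydroxyl to give 11, now as an isolated compound. A separate closure with Ph3PAuNTf2 leads to 12.

Step 11.
- Risk: failure of the hindered tertiary alcohol to capture the aroyl electrophile, with competing attack of the acylium ion on the dienol ether carbon C4 or loss of silyl groups.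
- Fallback, from 12 back to 17: the ester bond is made with a sterically undemanding acylketene, and the arene is built afterwards by folding of a poly-beta-carbonyl chain.
- Commercial 2,2,6-trimethyl-4H-1,3-dioxin-4-one is deprotonated with LiN(SiMe3)2 and acetylated with acetyl chloride to the keto-dioxinone F3.
- The dianion of F3 (LiN(i-Pr)2, 2 equiv) is acetylated at the terminal carbon with N-methoxy-N-methylacetamide to the diketo-dioxinone F4.
- In toluene at 110 °C F4 loses acetone by a retro-hetero-Diels–Alder reaction to the acylketene F5. The C7 hydroxyl of 12 captures it as the 3,5,7-trioxooctanoate F6.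
- K2CO3 in CH2Cl2–i-PrOH followed by brief acid treatment should fold F6 by aldol condensation and dehydration into the free orsellinate F7.
- TBSCl and imidazole silylate both phenols (and any bared primary alcohol) to give 17.

Step 16.
- Risk: conjugate addition to the extended iminium ion instead of 1,2-addition, oxa-6π ring closure of the Z-dienone, aerial dehydrogenation of the dione half, or poor control of the C5=CH geometry.
- Fallback, from 20 and 21 back to 22: the equilibrating amine catalysis is replaced by a stepwise, kinetically controlled aldol addition and a separate elimination.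
- TBSOTf and Et3N convert 20 into the C6 silyl dienol ether F8.
- A Mukaiyama aldol addition of F8 to 21 with BF3·OEt2 at −78 °C should give the C5 aldol F9. It forms as a mixture at its two new centres, both of which are erased.
- Catalytic camphorsulfonic acid then ionises the allylic carbinol next to the electron-rich trienol ether. Loss of the acidic C5 proton gives 22.

**Further compounds**
F1 | step 8 | (1S,5R)-1-acetyl-5-(TBSO)-3-enynyl-2-(TESOCH2)cyclopent-2-en-1-ol | CC(=O)[C@]1(O)C(CO[Si](CC)(CC)CC)=C(C#C/C=C/CO[Si](C)(C)C(C)(C)C)C[C@H]1O[Si](C)(C)C(C)(C)C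
F2 | step 8 | (5R,6R)-5-(TBSO)-6-hydroxy-6-methyl-3-enynyl-2-(TESOCH2)cyclohex-2-en-1-one | CC[Si](CC)(CC)OCC1=C(C#C/C=C/CO[Si](C)(C)C(C)(C)C)C[C@@H](O[Si](C)(C)C(C)(C)C)[C@@](C)(O)C1=O
F3 | step 11 | 2,2-dimethyl-6-(2-oxopropyl)-4H-1,3-dioxin-4-one | CC(=O)CC1=CC(=O)OC(C)(C)O1
F4 | step 11 | 2,2-dimethyl-6-(2,4-dioxopentyl)-4H-1,3-dioxin-4-one | CC(=O)CC(=O)CC1=CC(=O)OC(C)(C)O1
F5 | step 11 | 3,5,7-trioxooct-1-en-1-one (acylketene) | CC(=O)CC(=O)CC(=O)C=C=O
F6 | step 11 | C7 3,5,7-trioxooctanoate of 12 | CC(C)(C)[Si](C)(C)OC/C=C/C1=CC2=C(CO1)C(=O)[C@](C)(OC(=O)CC(=O)CC(=O)CC(C)=O)[C@H](O[Si](C)(C)C(C)(C)C)C2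
F7 | step 11 | C7 orsellinate of 12 with free phenols | CC(C)(C)[Si](C)(C)OC/C=C/C1=CC2=C(CO1)C(=O)[C@](C)(OC(=O)c1c(C)cc(O)cc1O)[C@H](O[Si](C)(C)C(C)(C)C)C2
F8 | step 16 | C6 TBS dienol ether of 20 | CC(=O)OC/C=C/C1=CC2=C(CO1)C(=O)[C@](C)(OC(=O)c1c(C)cc(O[Si](C)(C)C(C)(C)C)cc1O[Si](C)(C)C(C)(C)C)C(O[Si](C)(C)C(C)(C)C)=C2
F9 | step 16 | C5 aldol of 20 and 21 (epimers at C5 and at the carbinol) | CC(=O)OC/C=C/C1=CC2=C(CO1)C(=O)[C@](C)(OC(=O)c1c(C)cc(O[Si](C)(C)C(C)(C)C)cc1O[Si](C)(C)C(C)(C)C)C(=O)C2C(O)/C=C/C1=CC2=C(CO1)C(=O)[C@](C)(OC(=O)c1c(C)cc(O[Si](C)(C)C(C)(C)C)cc1O[Si](C)(C)C(C)(C)C)[C@H](O)C2
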